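The hour was my unit, and what I counted in it was doublings of X.

| flask | D | Q | temperature | remark | time |
|---|---|---|---|---|---|
| dusk | 0.014 M | 17 mM (held) | 76 °C | run made earlier |  |
| spring | 0.056 M | 17 mM (held) | 90 °C | run made earlier |  |
| Monday's | 0.028 M | 17 mM (held) | 70 °C |  | 4.0 h |
| Friday's | 0.028 M | 17 mM (held) | 95 °C |  | 4.0 h |

dusk run (percent of the D charged)

| time / h | X / % | D / % |
|---|---|---|
| 0.417 | 0.2 | 99.5 |
| 0.833 | 0.1 | 99.8 |
| 2.00 | 1.3 | 98.8 |
| 5.00 | 23.8 | 75.6 |

spring run (percent of the D charged)

| time / min | X / % | D / % |
|---|---|---|
| 10.0 | 0 | 99.7 |
| 20.0 | 0 | 99.7 |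
| 40.0 | 0.3 | 98.8 |
| 120 | 18.5 | 81.4 |

(scatter of a reading: 0.3 percentage points)

- which of these there is most of at the end, counted by the D in it, Monday's (X / D)
- which of these there is most of at the end, counted by the D in it, Friday's (X / D)
- final amount of the leader among these, as a percentage of the D charged, in Monday's
- final amount of the leader among these, as a percentage of the D charged, in Friday's

- the numbers in the tables scatter with a standard deviation of 0.3 percentage points
- at the start none of Q is in solution
- a reading or a percentage of X counts all its forms, free or not

In both earlier runs X lay near zero for a long stretch (an induction period) and then climbed, so I took X to feed its own making. Between the last two dusk readings X doubled every 0.715 h: this is the doubling time of X, the time in which X doubles once it has taken off.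

The ladder of times ran upward from there. On the lowest rung stood the spring run's doubling time, 0.224 h, a weak reading, since its foot is X at 0.3% against a scatter of 0.3 percentage points. Next came the dusk value, then the 4.0 h of the new flasks. Highest stood the half-life of D before take-off, 107 h, read from the dusk run's 1.3% of X at 2.00 h, a reading far longer than the 4.0 h of the new flasks. So the quiet stretch leaves a small seed of X, and the doublings make the rest.

For Monday's I started from that dusk seed and kept the dusk doubling time, taking the larger charge and the colder bath to cancel, since the two runs had changed both together. That left 2.80 doublings, so X near 9.03% and D leading near 91.0%. For Friday's I started from the spring run's 18.5% at 120 min and kept the spring doubling time: 8.93 doublings against room for 2.43. So X leads, but the count gave me no height.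

The forecast, holding for Friday's that “4 h is well past induction”, said D at 95% for Monday's and X at 96% for Friday's. Monday's flask gave D at 87.0%. Friday's flask gave X at 74.6%.

    D + Z + X → 2 X (k = 0.973 M⁻² s⁻¹, Ea = 58.0 kJ mol⁻¹)
    D + Z → X (k = 1.33 × 10⁻⁴ M⁻¹ s⁻¹, Ea = 65.0 kJ mol⁻¹)
    E ⇌ X, rate k3*(cs3 - [X]) while solid is left; crystals form when [X] > cs3 (solubility = 15.0 mM, k = 0.00395 s⁻¹)
    Q ⇌ Z, rate k4*(csat - [Z]) (kL = 1.30 × 10⁻⁴ s⁻¹)
    (constants at 70 °C)

On Monday's, X went from 1.05% to 13.0% in the second half of the run, doubling on average every 0.553 h against my 0.715 h. On Monday's the step D + Z + X → 2 X used D at 0.70 of the rate of D + Z → X at 1.29 h, and at 27 times that rate at 4.00 h.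

A further flask, like Monday's but with 0.0070 M of D, has the same bath, and the rate of D + Z + X → 2 X carries c_D, so I stretched my doubling time to 2.86 h. From the same seed that is 0.699 doublings and X near 2.11%; the computed flask gave 2.84%.

All runs stem from a simulated flask from invented constants; the scatter is artificial.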